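**Strategy.** Everything rests on disconnecting the O1–C8a aryl ether bond of ring C. Because O1 joins the C2 carbinol carbon to C8a of ring A, ortho to C4a and its C4 side chain, an open-chain (S)-C2 alcohol can be closed onto an ortho aryl bromide by palladium-catalysed C–O coupling. That single operation builds the pyran ring with C2 already fixed, while C4 stays a silyl-protected alcohol so no enolisable ketone can open the ring. The precursor is a 1,3-diarylpropane-1,3-diol mono-TBS ether: free (S)-hydroxyl at C2, OTBS at C4, bromine at C8a, MOM ethers on all four phenols and the prenyl group at C2′; it comes from an aldol union followed by oxazaborolidine reduction.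

Key step: step 9

Remark: C4 (the silyloxy/hydroxy carbon) arises racemic in step 6 and is carried as a mixture of both configurations until it is oxidised in step 11, so its descriptor is left open in the names and SMILES of 15–21; C2 is (S) from step 8 onward. (MOM = methoxymethyl, TBS = tert-butyldimethylsilyl.)

**Route**

Step 1
Reactants: 1 4-bromocatechol
Product: 2 4-bromo-1,2-bis(methoxymethoxy)benzene
Conditions: MOMCl (2.5 equiv), iPr2NEt (3 equiv), CH2Cl2, 0 °C → rt
Reagents that add atoms: chloromethyl methyl ether (MOMCl), COCCl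
Why: O-alkylation of both phenols with the chloromethyl ether under amine base (MOM protection) is routine for catechols and installs the ortho-directing groups needed in step 2.

Step 2
Reactants: 2 4-bromo-1,2-bis(methoxymethoxy)benzene; 3 prenyl bromide
Product: 6 1-bromo-3,4-bis(methoxymethoxy)-2-(3-methylbut-2-en-1-yl)benzene, via aryllithium 4 (not isolated), via arylcopper 5 (not isolated)
Conditions: LDA (1.1 equiv, commercial solution), THF, −78 °C; CuBr·SMe2 (1.1 equiv), −78 → −40 °C; prenyl bromide (1.5 equiv), −78 → −20 °C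
Reagents that add atoms: prenyl bromide (3), CC(C)=CCBr
Why: Directed ortho-metalation with the amide base (no Br/Li exchange) should remove the proton flanked by OMOM and Br, the most acidic site, and transmetalation to copper both suppresses aryne formation from the ortho-bromoaryllithium and steers the allylic substitution of prenyl bromide to its α-carbon (SN2), giving the linear prenyl arene.

Step 3
Reactants: 6 1-bromo-3,4-bis(methoxymethoxy)-2-(3-methylbut-2-en-1-yl)benzene
Product: 9 1-[3,4-bis(methoxymethoxy)-2-(3-methylbut-2-en-1-yl)phenyl]ethan-1-one, via aryllithium 7 (not isolated), via lithium hemiaminalate 8 (not isolated)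
Conditions: n-BuLi (1.05 equiv), THF, −78 °C; MeC(O)N(OMe)Me (1.5 equiv), −78 → 0 °C; then H2O
Reagents that add atoms: N-methoxy-N-methylacetamide, CC(=O)N(C)OC
Why: Bromine–lithium exchange followed by acylation with the Weinreb amide stops at the ketone because the chelated tetrahedral adduct collapses only on aqueous work-up.

Step 4
Reactants: 10 5-bromoresorcinol
Product: 12 2-bromo-4,6-dihydroxybenzaldehyde, via iminium salt 11 (not isolated)
Conditions: POCl3 (1.2 equiv), DMF (1.5 equiv), MeCN, 0 °C → rt; then H2O, 50 °C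
Reagents that add atoms: N,N-dimethylformamide, CN(C)C=O (formyl carbon); water, O (carbonyl oxygen)
Why: Vilsmeier–Haack formylation of the electron-rich resorcinol ring should occur para to one hydroxyl and ortho to the other (C4/C6, equivalent here and next to bromine), the usual site for 5-substituted resorcinols, and hydrolysis of the iminium salt releases the aldehyde.

Step 5
Reactants: 12 2-bromo-4,6-dihydroxybenzaldehyde
Product: 13 2-bromo-4,6-bis(methoxymethoxy)benzaldehyde
Conditions: MOMCl (3 equiv), iPr2NEt (4 equiv), DMF, 0 °C → rt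
Reagents that add atoms: chloromethyl methyl ether (MOMCl), COCCl
Why: MOM protection of both phenols, including the hydrogen-bonded ortho hydroxyl, removes the acidic protons before the enolate addition and matches the B-ring protection.

Step 6
Reactants: 9 1-[3,4-bis(methoxymethoxy)-2-(3-methylbut-2-en-1-yl)phenyl]ethan-1-one; 13 2-bromo-4,6-bis(methoxymethoxy)benzaldehyde
Product: 16 racemic 3-[2-bromo-4,6-bis(methoxymethoxy)phenyl]-1-[3,4-bis(methoxymethoxy)-2-(3-methylbut-2-en-1-yl)phenyl]-3-hydroxypropan-1-one, via lithium enolate 14 (not isolated), via lithium aldolate 15 (not isolated)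
Conditions: LDA (1.1 equiv), THF, −78 °C; then 13, −78 °C; AcOH quench at −78 °C
Reagents that add atoms: none
Why: Kinetic deprotonation of the methyl ketone and crossed aldol addition of the lithium enolate to the non-enolisable aldehyde forms the C3–C4 bond; the new C4 carbinol is racemic, which is immaterial because C4 becomes a ketone in step 11, and the cold acidic quench prevents retro-aldol cleavage or dehydration.

Step 7
Reactants: 16 racemic aldol adduct
Product: 17 racemic 3-[2-bromo-4,6-bis(methoxymethoxy)phenyl]-1-[3,4-bis(methoxymethoxy)-2-(3-methylbut-2-en-1-yl)phenyl]-3-[(tert-butyldimethylsilyl)oxy]propan-1-one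
Conditions: TBSOTf (1.5 equiv), 2,6-lutidine (3 equiv), CH2Cl2, −78 → 0 °C
Reagents that add atoms: tert-butyldimethylsilyl triflate, CC(C)(C)[Si](C)(C)OS(=O)(=O)C(F)(F)F
Why: Silylation of the hindered benzylic hydroxyl with the silyl triflate and a hindered pyridine base is fast at low temperature and neither enolises the ketone nor triggers β-elimination.

Step 8
Reactants: 17 racemic β-silyloxy ketone
Product: 19 (1S,3RS)-3-[2-bromo-4,6-bis(methoxymethoxy)phenyl]-1-[3,4-bis(methoxymethoxy)-2-(3-methylbut-2-en-1-yl)phenyl]-3-[(tert-butyldimethylsilyl)oxy]propan-1-ol, via borate ester 18 (not isolated)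
Conditions: (R)-2-methyl-CBS-oxazaborolidine (20 mol%), catecholborane (2 equiv), toluene, −78 → −30 °C; aqueous work-up
Reagents that add atoms: none
Why: Corey–Bakshi–Shibata reduction: the ketone binds the catalyst boron anti to its aryl group (the larger substituent, CH2 being the smaller) and hydride is delivered from the nitrogen-bound borane, so the (R)-catalyst should give the (S)-carbinol from both enantiomers of 17 under reagent control, while catecholborane as hydride source leaves the prenyl alkene untouched.

Step 9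
Reactants: 19 (1S)-carbinol bromo diol mono-TBS ether
Product: 20 (2S,4RS)-4-[(tert-butyldimethylsilyl)oxy]-5,7-bis(methoxymethoxy)-2-[3,4-bis(methoxymethoxy)-2-(3-methylbut-2-en-1-yl)phenyl]chromane
Conditions: Pd(OAc)2 (5 mol%), 2-(di-tert-butylphosphino)-1,1′-binaphthyl (7 mol%), Cs2CO3 (1.5 equiv), toluene, 80 °C
Reagents that add atoms: none
Why: Pd(0) carrying the bulky, electron-rich di-tert-butylbiarylphosphine inserts into the C8a–Br bond, the C2 hydroxyl binds and is deprotonated by carbonate to give a seven-membered aryl-palladium alkoxide, and C–O reductive elimination forms O1–C8a. The closest known reaction type is the Buchwald–Hartwig-type intramolecular etherification of aryl bromides with tethered secondary alcohols, which turns enantioenriched carbinols into chromans. The one ring formed is pyran ring C, closed in a 6-exo sense by the C2 oxygen onto the aryl carbon. No stereocentre is created: C2 keeps its (S) configuration because its C–O bond is never broken, and C4 is a spectator that is oxidised later. The step needs reductive elimination to outrun β-hydride elimination of the palladium alkoxide, which the hindered ligand and the weak, sparingly soluble base are chosen to secure. Chemoselectivity rests on the substrate having one free hydroxyl only, MOM-capped phenols and a C4 silyl ether that can neither enolise nor eliminate, so retro-aldol cleavage and chalcone formation are excluded.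

Step 10
Reactants: 20 (2S)-4-O-TBS-flavan
Product: 21 (2S,4RS)-5,7-bis(methoxymethoxy)-2-[3,4-bis(methoxymethoxy)-2-(3-methylbut-2-en-1-yl)phenyl]chroman-4-ol
Conditions: TBAF (1.5 equiv), THF, 0 °C → rt; then H2O
Reagents that add atoms: none
Why: Fluoride-induced cleavage of the Si–O bond, driven by the strength of the Si–F bond, frees the C4 alcohol without touching the MOM acetals, the aryl ether or C2.

Step 11
Reactants: 21 (2S)-flavan-4-ol
Product: 22 (2S)-5,7-bis(methoxymethoxy)-2-[3,4-bis(methoxymethoxy)-2-(3-methylbut-2-en-1-yl)phenyl]chroman-4-one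
Conditions: Dess–Martin periodinane (1.5 equiv), NaHCO3, CH2Cl2, 0 °C → rt
Reagents that add atoms: none
Why: Dess–Martin oxidation of the secondary benzylic alcohol under bicarbonate buffering converts both C4 epimers into the same ketone under near-neutral conditions, so neither the acid-labile flavan-4-ol nor the base-labile C2 centre of the flavanone is put at risk.

Step 12
Reactants: 22 (2S)-tetra-O-MOM flavanone
Product: 23 (2S)-5,7-dihydroxy-2-[3,4-dihydroxy-2-(3-methylbut-2-en-1-yl)phenyl]chroman-4-one (CNP0204979.1)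
Conditions: 3 M aq. HCl/MeOH (1:4), 50 °C; work-up kept at pH 5–6
Reagents that add atoms: none
Why: Acid-catalysed solvolysis of the four aryl methoxymethyl acetals in methanol frees the phenols, and at moderate temperature and acidity the flavanone C2 centre (racemised only through base-induced ring opening) and the prenyl alkene should survive.

**Compound list**

1 | 4-bromocatechol (4-bromobenzene-1,2-diol) | Oc1ccc(Br)cc1O | starting material
2 | 4-bromo-1,2-bis(methoxymethoxy)benzene | COCOc1ccc(Br)cc1OCOC | intermediate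
3 | prenyl bromide (1-bromo-3-methylbut-2-ene) | CC(C)=CCBr | starting material
4 | [6-bromo-2,3-bis(methoxymethoxy)phenyl]lithium | [Li]c1c(Br)ccc(OCOC)c1OCOC | intermediate
5 | [6-bromo-2,3-bis(methoxymethoxy)phenyl]copper | [Cu]c1c(Br)ccc(OCOC)c1OCOC | intermediate
6 | 1-bromo-3,4-bis(methoxymethoxy)-2-(3-methylbut-2-en-1-yl)benzene | CC(C)=CCc1c(Br)ccc(OCOC)c1OCOC | intermediate
7 | [3,4-bis(methoxymethoxy)-2-(3-methylbut-2-en-1-yl)phenyl]lithium | [Li]c1ccc(OCOC)c(OCOC)c1CC=C(C)C | intermediate
8 | lithium 1-[3,4-bis(methoxymethoxy)-2-(3-methylbut-2-en-1-yl)phenyl]-1-[methoxy(methyl)amino]ethan-1-olate (tetrahedral adduct) | CC(O[Li])(N(C)OC)c1ccc(OCOC)c(OCOC)c1CC=C(C)C | intermediate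
9 | 1-[3,4-bis(methoxymethoxy)-2-(3-methylbut-2-en-1-yl)phenyl]ethan-1-one | CC(=O)c1ccc(OCOC)c(OCOC)c1CC=C(C)C | intermediate
10 | 5-bromoresorcinol (5-bromobenzene-1,3-diol) | Oc1cc(O)cc(Br)c1 | starting material
11 | [(2-bromo-4,6-dihydroxyphenyl)methylidene]dimethyliminium chloride | C[N+](C)=Cc1c(O)cc(O)cc1Br.[Cl-] | intermediate
12 | 2-bromo-4,6-dihydroxybenzaldehyde | O=Cc1c(O)cc(O)cc1Br | intermediate
13 | 2-bromo-4,6-bis(methoxymethoxy)benzaldehyde | COCOc1cc(Br)c(C=O)c(OCOC)c1 | intermediate
14 | lithium enolate of ketone 9 | [Li]OC(=C)c1ccc(OCOC)c(OCOC)c1CC=C(C)C | intermediate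
15 | lithium aldolate (lithium alkoxide of 16) | CC(C)=CCc1c(C(=O)CC(O[Li])c2c(Br)cc(OCOC)cc2OCOC)ccc(OCOC)c1OCOC | intermediate
16 | racemic 3-[2-bromo-4,6-bis(methoxymethoxy)phenyl]-1-[3,4-bis(methoxymethoxy)-2-(3-methylbut-2-en-1-yl)phenyl]-3-hydroxypropan-1-one | CC(C)=CCc1c(C(=O)CC(O)c2c(Br)cc(OCOC)cc2OCOC)ccc(OCOC)c1OCOC | intermediate
17 | racemic 3-[2-bromo-4,6-bis(methoxymethoxy)phenyl]-1-[3,4-bis(methoxymethoxy)-2-(3-methylbut-2-en-1-yl)phenyl]-3-[(tert-butyldimethylsilyl)oxy]propan-1-one | CC(C)=CCc1c(C(=O)CC(O[Si](C)(C)C(C)(C)C)c2c(Br)cc(OCOC)cc2OCOC)ccc(OCOC)c1OCOC | intermediate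
18 | 2-{[(1S)-carbinol of 19]oxy}-1,3,2-benzodioxaborole (catechol borate ester of 19) | CC(C)=CCc1c([C@@H](OB2Oc3ccccc3O2)CC(O[Si](C)(C)C(C)(C)C)c2c(Br)cc(OCOC)cc2OCOC)ccc(OCOC)c1OCOC | intermediate
19 | (1S,3RS)-3-[2-bromo-4,6-bis(methoxymethoxy)phenyl]-1-[3,4-bis(methoxymethoxy)-2-(3-methylbut-2-en-1-yl)phenyl]-3-[(tert-butyldimethylsilyl)oxy]propan-1-ol (key-step precursor, both C3 epimers) | CC(C)=CCc1c([C@@H](O)CC(O[Si](C)(C)C(C)(C)C)c2c(Br)cc(OCOC)cc2OCOC)ccc(OCOC)c1OCOC | intermediate
20 | (2S,4RS)-4-[(tert-butyldimethylsilyl)oxy]-5,7-bis(methoxymethoxy)-2-[3,4-bis(methoxymethoxy)-2-(3-methylbut-2-en-1-yl)phenyl]chromane (key-step product) | CC(C)=CCc1c([C@@H]2CC(O[Si](C)(C)C(C)(C)C)c3c(OCOC)cc(OCOC)cc3O2)ccc(OCOC)c1OCOC | intermediate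
21 | (2S,4RS)-5,7-bis(methoxymethoxy)-2-[3,4-bis(methoxymethoxy)-2-(3-methylbut-2-en-1-yl)phenyl]chroman-4-ol | CC(C)=CCc1c([C@@H]2CC(O)c3c(OCOC)cc(OCOC)cc3O2)ccc(OCOC)c1OCOC | intermediate
22 | (2S)-5,7-bis(methoxymethoxy)-2-[3,4-bis(methoxymethoxy)-2-(3-methylbut-2-en-1-yl)phenyl]chroman-4-one | CC(C)=CCc1c([C@@H]2CC(=O)c3c(OCOC)cc(OCOC)cc3O2)ccc(OCOC)c1OCOC | intermediate
23 | (2S)-5,7-dihydroxy-2-[3,4-dihydroxy-2-(3-methylbut-2-en-1-yl)phenyl]chroman-4-one (CNP0204979.1) | CC(C)=CCc1c([C@@H]2CC(=O)c3c(O)cc(O)cc3O2)ccc(O)c1O | target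

**Totals and risks**

Total step count: 12. Longest linear sequence: 10 steps (steps 1–3 and 6–12); the A-ring aldehyde is made in 2 steps (4 and 5) and joins at step 6.

Steps most likely to fail:

1. Step 9 (key step). What may go wrong:
   - β-hydride elimination from the palladium alkoxide followed by C–H reductive elimination (net loss of bromine and oxidation at C2);
   - slow oxidative addition next to the bulky benzylic silyl ether;
   - a base-induced O→O silyl shift that masks the C2 hydroxyl.

   Fallback: close the same ring through the complementary O1–C2 bond by Mitsunobu etherification with inversion. It sets out from ketone 17. Reduction with (S)-2-methyl-CBS-oxazaborolidine and catecholborane should give the (1R)-carbinol bromide F1. Miyaura borylation (Pd(dppf)Cl2, B2pin2, KOAc, dioxane, 85 °C) should give the (1R)-carbinol pinacol boronate F2. Oxidation (NaBO3·4H2O, THF/H2O, rt) should give the (1R)-carbinol phenol F3. PPh3/DIAD in THF at 0 °C should then displace the activated (R)-carbinol by the phenol oxygen with inversion, returning to the route at 20. Partial ionisation of the electron-rich benzylic carbinol is the weak point of this alternative.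

2. Step 8. What may go wrong: insufficient facial discrimination, because both ketone substituents are large and one enantiomer of racemic 17 may be mismatched with the catalyst; or a sluggish reduction of the hindered, electron-rich aryl ketone.

   Fallback: resolution in place of asymmetric reduction. It sets out from 17. NaBH4 (MeOH/THF, 0 °C) should give the stereorandom carbinol F4. Acylative kinetic resolution with (R)-benzotetramisole (5 mol%), isobutyric anhydride (0.6 equiv) and iPr2NEt in CHCl3 at 0 °C should, by the sense established for 1-arylalkanols, esterify the (R)-carbinols as the (1R)-isobutyrate F5 and leave the (S)-carbinols. These are separated by chromatography and are compound 19, where the route is rejoined.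

3. Step 12. What may go wrong: acid-promoted cyclisation of the 2′-prenyl group onto the liberated 3′-hydroxyl, addition of HCl or methanol across the alkene, or erosion of the C2 configuration on prolonged heating.

   Fallback: replace protic solvolysis by aprotic silyl-transfer cleavage. It sets out from 22. TMSOTf/2,2′-bipyridyl (CH2Cl2, 0 °C) should exchange each aryl MOM acetal for a trimethylsilyl ether, giving the tetrakis(trimethylsilyl) ether F6. This is hydrolysed with H2O/THF at rt under neutral conditions to the target 23.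

**Further compounds**

F1 | step 9 | (1R,3RS)-3-[2-bromo-4,6-bis(methoxymethoxy)phenyl]-1-[3,4-bis(methoxymethoxy)-2-(3-methylbut-2-en-1-yl)phenyl]-3-[(tert-butyldimethylsilyl)oxy]propan-1-ol | CC(C)=CCc1c([C@H](O)CC(O[Si](C)(C)C(C)(C)C)c2c(Br)cc(OCOC)cc2OCOC)ccc(OCOC)c1OCOC
F2 | step 9 | (1R,3RS)-1-[3,4-bis(methoxymethoxy)-2-(3-methylbut-2-en-1-yl)phenyl]-3-[2-(4,4,5,5-tetramethyl-1,3,2-dioxaborolan-2-yl)-4,6-bis(methoxymethoxy)phenyl]-3-[(tert-butyldimethylsilyl)oxy]propan-1-ol | CC(C)=CCc1c([C@H](O)CC(O[Si](C)(C)C(C)(C)C)c2c(B3OC(C)(C)C(C)(C)O3)cc(OCOC)cc2OCOC)ccc(OCOC)c1OCOC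
F3 | step 9 | (1R,3RS)-1-[3,4-bis(methoxymethoxy)-2-(3-methylbut-2-en-1-yl)phenyl]-3-[2-hydroxy-4,6-bis(methoxymethoxy)phenyl]-3-[(tert-butyldimethylsilyl)oxy]propan-1-ol | CC(C)=CCc1c([C@H](O)CC(O[Si](C)(C)C(C)(C)C)c2c(O)cc(OCOC)cc2OCOC)ccc(OCOC)c1OCOC
F4 | step 8 | 3-[2-bromo-4,6-bis(methoxymethoxy)phenyl]-1-[3,4-bis(methoxymethoxy)-2-(3-methylbut-2-en-1-yl)phenyl]-3-[(tert-butyldimethylsilyl)oxy]propan-1-ol, all stereoisomers | CC(C)=CCc1c(C(O)CC(O[Si](C)(C)C(C)(C)C)c2c(Br)cc(OCOC)cc2OCOC)ccc(OCOC)c1OCOC
F5 | step 8 | (1R,3RS)-3-[2-bromo-4,6-bis(methoxymethoxy)phenyl]-1-[3,4-bis(methoxymethoxy)-2-(3-methylbut-2-en-1-yl)phenyl]-3-[(tert-butyldimethylsilyl)oxy]propyl 2-methylpropanoate | CC(C)=CCc1c([C@H](OC(=O)C(C)C)CC(O[Si](C)(C)C(C)(C)C)c2c(Br)cc(OCOC)cc2OCOC)ccc(OCOC)c1OCOC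
F6 | step 12 | (2S)-5,7-bis(trimethylsilyloxy)-2-[3,4-bis(trimethylsilyloxy)-2-(3-methylbut-2-en-1-yl)phenyl]chroman-4-one | CC(C)=CCc1c([C@@H]2CC(=O)c3c(O[Si](C)(C)C)cc(O[Si](C)(C)C)cc3O2)ccc(O[Si](C)(C)C)c1O[Si](C)(C)C
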